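# Proposed total synthesis of CNP0277410.0 (22) by aryne annulation of a 2-aryl-3-hydroxyacrylate

Compound numbers used throughout: ring B enol ester 13, aryne precursor 18, aryne 19, protected isoflavone 20, target 22. The full list follows the steps.

## The problem

The target 22 is an isoflavone: a 5,7-dihydroxylated ring A is fused through C4a and C8a to the pyranone ring C, and ring B is attached at C3. Ring B is pentasubstituted, with 2'-OH, the 3-hydroxy-3-methylbutyl chain at C3', 4'-OH and 5'-OMe in a row. The chain must therefore be placed between two oxygens, and one methyl ether must be kept apart from four phenols that are free at the end. There is no stereocenter, so nothing has to be set and nothing can relay control; the only geometric demand is that O1 and C4 lie cis across C2=C3, which ring C enforces. The tertiary alcohol is the most fragile group: under strong acid it ionizes and is trapped by the neighbouring 2'- or 4'-phenol as a 2,2-dimethylchroman, or it eliminates, so the last unmasking must be gentle. The chromone is opened by strong base or nucleophiles at C2, its C2=C3 bond can be over-reduced, and the free polyphenol is easily oxidized, which argues for unveiling the phenols only at the end. The feature that invites a convergent closure of ring C is that O1 and C4 sit on the adjacent ring A carbons C8a and C4a, and that C4a has the C5 oxygen as its other neighbour. An aryne spanning C4a and C8a is polarized by that oxygen, so an oxygen nucleophile adds at C8a and the carbanion appears at C4a, ready to take up an acyl carbon.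

## Retrosynthesis

**Unmasking (22 ⇐ 21 ⇐ 20).** Only oxygen–protecting-group bonds are cut: two aryl methoxymethyl ethers and the triethylsilyl ether of 21, and before them the two benzyl ethers of 20. Each ring needs its group earlier in the route: the benzyl ethers belong to the aryne precursor 18, and the two methoxymethyl groups direct the metalation that places the side chain. Hydrogenolysis comes first, while the acid-sensitive ring B array is still capped. The closing step then asks only for dilute acid, under which the silyl ether goes at once and the aryl acetals should follow before the tertiary alcohol ionizes.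

**Ring C (20 ⇐ 13 + 18, through 19).** O1–C8a and C4–C4a are cut together. This removes ring C and divides the molecule into the ring A aryne 19 and the three-carbon enol ester 13, which already carries ring B on the future C3. The neighbouring cuts are weaker here. Cutting C3–C1' (cross-coupling) leaves ring C to be built separately on a ring A ketone. Cutting O1–C2 and C2–C3 (the deoxybenzoin way) requires Friedel–Crafts acylation of ring A under Lewis acids that the acetals and silyl ether of ring B would not survive. The chosen cut needs no carbonyl group on ring A and no differentiation of its three oxygens, because the benzyloxy group next to the triple bond of 19 decides which aryne carbon takes the oxygen. The forward reaction must deliver three things: O- and not C-arylation of the ambident enolate of 13, addition at the aryne carbon remote from the flanking ether, and acyl capture by the aryl anion before it is protonated.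

**Aryne precursor (18 ⇐ 15 ⇐ 14).** The C–Si and O–S bonds of 18 are traced back to bromophenol 15 by O-silylation, bromine–lithium exchange with a 1,3-shift of silicon from oxygen to carbon, and O-triflation. The C–Br bond of 15 comes from ortho-bromination of the symmetric phenol 14, whose two ortho positions are equivalent. The precursor is thus two steps from a purchasable phenol. The forward sequence must exchange bromine faster than it deprotonates a benzylic position.

**Enol ester (13 ⇐ 12).** The C2–C3 bond is cut: the future C2 is added as a formyl group to the benzylic carbon of arylacetate 12 by a crossed Claisen condensation. Bringing C2 and C3 in together would need an aryl–vinyl coupling and a later unmasking of the enol. Formylation starts from a stable ester and gives the enol directly.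

**Arylacetate (12 ⇐ 11 ⇐ 10 ⇐ 9).** The C1'–CH2 bond is cut to aryl bromide 11 and an acetate zinc enolate, joined under palladium catalysis. The C–Br bond comes from electrophilic substitution on 9, where the only position ortho and para to the two acetal oxygens is the future C1'. The silyl ether (11 from 10) is put on in between, so that neither the enolate chemistry nor the aryne step meets a free hydroxyl. A formylation and homologation sequence at the same carbon would cost several more steps.

**Side chain (9 ⇐ 8 ⇐ 5 + 6).** The tertiary C–O bond is cut by Markovnikov hydration of the prenyl group of 8. The C3'–CH2 bond is cut by allylation, with prenyl bromide 6, of the aryllithium 7 formed between the two acetal oxygens of 5. This is the step for which the methoxymethyl groups are needed; no electrophilic substitution would enter this doubly flanked position selectively.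

**Oxygen pattern (5 ⇐ 4 ⇐ 2 ⇐ 1).** The 1,2,4-trioxygenated ring with one methyl ether is traced to isovanillin 1. Its formyl group is exchanged for oxygen by Baeyer–Villiger oxidation (2 to 4 through formate 3), which places the new oxygen para to the methoxy group. The two phenols are capped one before and one after. The methyl ether of the target is thus bought, not made.

## Roads not taken

**Alternative 1:** Ring B is taken apart into the acyclic methyl ketone A1 and the acrylate A2, cutting C1'–C6' and C3'–C4'. In the forward key step the kinetic lithium enolate on the methyl side of A1 adds to A2, and the other α-carbon of the ketone then attacks the ester to give the cyclohexane-1,3-dione enol A3, racemic at the methoxy-bearing carbon.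

- Merits: the chain ends up between two oxygens and the methoxy group next to one of them purely through the connectivity of the acyclic pieces, with no question of aromatic substitution regiochemistry. The racemic centre disappears on aromatization and is harmless.
- Weak points: A3 still has to be dehydrogenated to a resorcinol, and its two oxygens then protected. C1' and C6' emerge as unfunctionalized CH2 groups, so the handle for joining ring B to the chromone has to be introduced afterwards. Ring C is not addressed at all. A 2-alkoxyacrylate is a sluggish Michael acceptor, and proton transfer between the two enolate sites of A1 can erode the regiocontrol of the annulation.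
- Comparison: this road is better in one respect, since its substitution pattern does not depend on a directed metalation (step 4) or a regioselective bromination (step 6). The chosen plan sets against this the cooperative directing effect of two acetal oxygens and a clear electronic bias in the bromination. It also reaches 9 from 1 in five steps, whereas a de novo ring would take at least as many and then rejoin the same endgame.

**Alternative 2:** Ring C is cut at C3–C4 and O1–C2 into the O-silyl salicyloyl chloride A4 and the styryl enamine A5. In the forward key step the β-carbon of A5 is acylated by A4; after desilylation the phenol adds to the aminomethylene carbon and the secondary amine leaves, giving A6, which is identical in structure with 20.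

- Merits: it is as convergent as the chosen plan and uses the same protecting groups. Each bond-forming event belongs to established reactivity (enamine C-acylation, addition–elimination on a vinylogous amide), so it needs no untested step. In this respect it is the stronger plan.
- Weak points: A4 is a 2,4,6-trioxygenated benzoyl chloride. Its parent acid decarboxylates easily, its carbonyl is flanked by two ortho substituents, and its preparation requires telling apart three ring A oxygens and forming an acid chloride without losing a silyl ether. A5 needs the ring B arylacetaldehyde, an electron-rich, enolizable and air-sensitive aldehyde, and an enamine that cannot be stored.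
- Comparison: the chosen plan sets against the precedent of this road a ring A partner (18) that is two steps from a purchasable phenol, carries no carbonyl group and needs no differentiation of its oxygens, and a ring B partner (13) that is one step from the stable ester 12. The price is an annulation without direct precedent.

**Alternative 3:** Ring B is built on a preformed chromone by Dötz benzannulation, cutting C5'–C6', C1'–C2' and C2'–C3'. The zerovalent chromium alkenyl(methoxy)carbene complex A8 reacts with the 3-ethynylchromone A7 and one carbonyl ligand to give A9, in which the C2' phenol is free.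

- Merits: all five ring B substituents are placed in one step. The regiochemistry is set by the terminal alkyne (the larger substituent ends up next to the new phenol), and the reaction class is established.
- Weak points: chromium is used stoichiometrically. A8, an α-alkoxy alkenyl carbene with a β-alkyl group, needs a multi-step preparation through a sensitive α-alkoxyvinyl metal species. A7 requires a 3-halochromone and an alkynylation, and its electrophilic C2 may compete for the carbene. The differentiated 2'-phenol of A9 is of no use, since both ring B phenols are free in 22. A benzene ring that can be bought is made from scratch.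
- Comparison: this road is better in that its key reaction type is known and in that it avoids the two regiochemical aromatic substitutions. The chosen plan sets against it metal-free ring construction, much shorter partner syntheses and aromatic starting materials.

Key step: step 12

Assumption: 3,5-bis(benzyloxy)phenol (14) is taken as a purchasable phenol; were it not at hand, partial O-benzylation of the parent triphenol would supply it and add one step to the short branch.

## Route

Step 1
Reactants: 1 isovanillin (3-hydroxy-4-methoxybenzaldehyde)
Product: 2 4-methoxy-3-(methoxymethoxy)benzaldehyde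
Conditions: MOMCl, i-Pr2NEt, CH2Cl2, 0 °C → rt
Reagents that add atoms: chloromethyl methyl ether (MOMCl), COCCl
Why: O-Alkylation of the phenol with an α-chloro ether (acetal protection); the aldehyde is not enolizable and is untouched, and this acetal later serves as a directing group in step 4.

Step 2
Reactants: 2 4-methoxy-3-(methoxymethoxy)benzaldehyde
Product: 4 4-methoxy-3-(methoxymethoxy)phenol, via aryl formate 3 (not isolated)
Conditions: mCPBA, CH2Cl2, rt; aq. NaHCO3 wash; K2CO3 (cat.), MeOH, rt
Reagents that add atoms: 3-chloroperoxybenzoic acid (mCPBA), OOC(=O)c1cccc(Cl)c1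
Why: Baeyer–Villiger oxidation: the electron-rich aryl group (para-methoxy) migrates in preference to hydride and gives the formate, which mild methanolysis cleaves to the phenol; aryl acetals tolerate the peracid at room temperature.

Step 3
Reactants: 4 4-methoxy-3-(methoxymethoxy)phenol
Product: 5 1-methoxy-2,4-bis(methoxymethoxy)benzene
Conditions: MOMCl, i-Pr2NEt, CH2Cl2, 0 °C → rt
Reagents that add atoms: chloromethyl methyl ether (MOMCl), COCCl
Why: Second acetal protection of a phenol; it completes the pair of ortho-directing groups that flank the future C3'.

Step 4
Reactants: 5 1-methoxy-2,4-bis(methoxymethoxy)benzene; 6 1-bromo-3-methylbut-2-ene (prenyl bromide)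
Product: 8 1-methoxy-2,4-bis(methoxymethoxy)-3-(3-methylbut-2-en-1-yl)benzene, via aryllithium 7 (not isolated)
Conditions: n-BuLi, THF, 0 °C; CuI (10 mol %), then 6, −78 °C → rt
Reagents that add atoms: none
Why: Directed ortho-metalation: the C–H between the two methoxymethoxy groups is the most acidic and doubly coordinated site; copper-mediated allylation with the primary bromide should then proceed at the primary carbon (SN2) and give the linear prenyl group.

Step 5
Reactants: 8 1-methoxy-2,4-bis(methoxymethoxy)-3-(3-methylbut-2-en-1-yl)benzene
Product: 9 4-[3-methoxy-2,6-bis(methoxymethoxy)phenyl]-2-methylbutan-2-ol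
Conditions: Co(acac)2 (20 mol %), PhSiH3, O2 (1 atm), THF, rt; aq. Na2S2O3
Reagents that add atoms: dioxygen, O=O
Why: Mukaiyama hydration: hydrogen-atom transfer from a cobalt hydride gives the tertiary radical (Markovnikov), which is trapped by O2 and reduced to the tertiary alcohol; the radical pathway avoids cationic participation of the neighbouring acetal oxygens.

Step 6
Reactants: 9 4-[3-methoxy-2,6-bis(methoxymethoxy)phenyl]-2-methylbutan-2-ol
Product: 10 4-[3-bromo-5-methoxy-2,6-bis(methoxymethoxy)phenyl]-2-methylbutan-2-ol
Conditions: NBS, MeCN, 0 °C
Reagents that add atoms: N-bromosuccinimide (NBS), O=C1CCC(=O)N1Br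
Why: Electrophilic aromatic bromination: of the two free ring positions one is ortho to one acetal oxygen and para to the other, while the second is ortho to the methoxy group only and has no second oxygen in conjugation, so bromine should enter at the future C1'.

Step 7
Reactants: 10 4-[3-bromo-5-methoxy-2,6-bis(methoxymethoxy)phenyl]-2-methylbutan-2-ol
Product: 11 {[4-(3-bromo-5-methoxy-2,6-bis(methoxymethoxy)phenyl)-2-methylbutan-2-yl]oxy}triethylsilane
Conditions: Et3SiCl, imidazole, DMAP (cat.), DMF, 40 °C
Reagents that add atoms: chlorotriethylsilane, CC[Si](Cl)(CC)CC
Why: Silylation of the tertiary alcohol removes the only hydroxyl proton besides the later enol before the enolate and aryne steps; the chlorosilane with imidazole is preferred to a silyl triflate, which could activate the aryl acetals.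

Step 8
Reactants: 11 {[4-(3-bromo-5-methoxy-2,6-bis(methoxymethoxy)phenyl)-2-methylbutan-2-yl]oxy}triethylsilane
Product: 12 methyl 2-{5-methoxy-2,4-bis(methoxymethoxy)-3-[3-methyl-3-(triethylsilyloxy)butyl]phenyl}acetate
Conditions: BrZnCH2CO2Me (generated beforehand from BrCH2CO2Me and Zn dust in THF), Pd2(dba)3 (2.5 mol %), XPhos (10 mol %), THF, 65 °C
Reagents that add atoms: (2-methoxy-2-oxoethyl)zinc bromide, COC(=O)C[Zn]Br
Why: Palladium-catalysed α-arylation of an ester zinc enolate (Reformatsky reagent in a Negishi-type coupling); the nearly neutral zinc enolate tolerates acetals and the silyl ether, and the bulky biarylphosphine is suited to an electron-rich, ortho-substituted aryl bromide.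

Step 9
Reactants: 12 methyl 2-{5-methoxy-2,4-bis(methoxymethoxy)-3-[3-methyl-3-(triethylsilyloxy)butyl]phenyl}acetate
Product: 13 methyl (Z)-3-hydroxy-2-{5-methoxy-2,4-bis(methoxymethoxy)-3-[3-methyl-3-(triethylsilyloxy)butyl]phenyl}prop-2-enoate
Conditions: NaH, HCO2Me, THF, 0 °C → rt; AcOH quench
Reagents that add atoms: methyl formate, COC=O
Why: Crossed Claisen condensation (C-formylation of the ester enolate), driven by formation of the stabilized enolate of the product; after mild acidification the product should rest as the hydrogen-bonded Z enol, which carries the future C2.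

Step 10
Reactants: 14 3,5-bis(benzyloxy)phenol
Product: 15 3,5-bis(benzyloxy)-2-bromophenol
Conditions: NBS, CH2Cl2, −78 °C → rt
Reagents that add atoms: N-bromosuccinimide (NBS), O=C1CCC(=O)N1Br
Why: Electrophilic bromination ortho to the free phenol in a non-polar solvent at low temperature; the two ortho positions are equivalent, so only monobromination and ortho against para selectivity need control.

Step 11
Reactants: 15 3,5-bis(benzyloxy)-2-bromophenol
Product: 18 3,5-bis(benzyloxy)-2-(trimethylsilyl)phenyl trifluoromethanesulfonate, via silyl ether 16 (not isolated), via lithium phenoxide 17 (not isolated)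
Conditions: (Me3Si)2NH, THF, 65 °C, then evaporation; n-BuLi, THF, −100 °C → −78 °C; Tf2O, −100 °C → rt
Reagents that add atoms: hexamethyldisilazane, C[Si](C)(C)N[Si](C)(C)C; trifluoromethanesulfonic anhydride, O=S(=O)(OS(=O)(=O)C(F)(F)F)C(F)(F)F
Why: O-Silylation, bromine–lithium exchange, 1,3-shift of silicon from oxygen to carbon (retro-Brook rearrangement) and O-triflation of the resulting phenoxide, the standard entry to ortho-silylaryl triflates; at −100 °C the exchange should outrun benzylic deprotonation.

Step 12
Reactants: 13 methyl (Z)-3-hydroxy-2-{5-methoxy-2,4-bis(methoxymethoxy)-3-[3-methyl-3-(triethylsilyloxy)butyl]phenyl}prop-2-enoate; 18 3,5-bis(benzyloxy)-2-(trimethylsilyl)phenyl trifluoromethanesulfonate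
Product: 20 5,7-bis(benzyloxy)-3-{5-methoxy-2,4-bis(methoxymethoxy)-3-[3-methyl-3-(triethylsilyloxy)butyl]phenyl}-4H-chromen-4-one, via aryne 19 (not isolated)
Conditions: CsF (4 equiv), 18 (1.5 equiv), THF, 65 °C
Reagents that add atoms: none
Why: Proposed new method: fluoride attacks the silicon of 18 and triflate leaves, releasing aryne 19, whose triple bond is distorted by the flanking benzyloxy group so that nucleophiles add at the remote carbon (future C8a) and the negative charge develops at the oxygen-flanked carbon (future C4a). The cesium enolate of 13, a vinylogous carboxylate, adds through its terminal oxygen (O1–C8a), and the aryl anion so formed attacks the ester carbonyl held cis on the Z enol ether in a 6-exo-trig acyl substitution (C4–C4a) that expels methoxide and closes ring C. The closest known reaction type is the aryne insertion and annulation of salicylate esters to xanthones (O-arylation followed by intramolecular acyl capture), whose conditions (CsF, THF, 65 °C) are taken over; the enol of a formylacetate has not been used in this role. No stereocenter is formed, and the chelated Z geometry of the enolate supplies the cis relation of O1 and C4 that ring closure needs. Three selectivities are required: regiochemistry on the aryne, secured by induction from the C5 benzyloxy group; O- over C-arylation, favoured because the enolate carbon is fully substituted and screened by the twisted, ortho-substituted ring B while the charge sits on oxygen with the large cesium counterion; and acyl capture over protonation of the aryl anion, favoured by the weakly protic medium, the six-membered intramolecular transition state and the absence of any hydroxyl other than the enol itself. An excess of 18 allows for aryne lost to the methoxide released by the ring closure.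

Step 13
Reactants: 20 5,7-bis(benzyloxy)-3-{5-methoxy-2,4-bis(methoxymethoxy)-3-[3-methyl-3-(triethylsilyloxy)butyl]phenyl}-4H-chromen-4-one
Product: 21 5,7-dihydroxy-3-{5-methoxy-2,4-bis(methoxymethoxy)-3-[3-methyl-3-(triethylsilyloxy)butyl]phenyl}-4H-chromen-4-one
Conditions: H2 (1 atm), Pd/C (10 %), EtOAc–THF, rt
Reagents that add atoms: none
Why: Hydrogenolysis of aryl benzyl ethers under neutral conditions; acetals, the aryl methyl ether and (in an aprotic solvent) the silyl ether are inert, and the reaction is to be stopped at hydrogen uptake for two benzyl groups to spare the C2=C3 bond.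

Step 14
Reactants: 21 5,7-dihydroxy-3-{5-methoxy-2,4-bis(methoxymethoxy)-3-[3-methyl-3-(triethylsilyloxy)butyl]phenyl}-4H-chromen-4-one
Product: 22 5,7-dihydroxy-3-[2,4-dihydroxy-3-(3-hydroxy-3-methylbutyl)-5-methoxyphenyl]-4H-chromen-4-one (CNP0277410.0)
Conditions: HCl (1 M), MeOH–THF, 0 °C → rt
Reagents that add atoms: none
Why: Acid-catalysed acetal exchange with methanol removes both aryl methoxymethyl groups and solvolysis removes the triethylsilyl ether; dilute acid at or below room temperature is chosen so that the tertiary alcohol does not ionize toward chroman formation or elimination.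

## Compound list

1 | isovanillin (3-hydroxy-4-methoxybenzaldehyde) | COc1ccc(C=O)cc1O | starting material
2 | 4-methoxy-3-(methoxymethoxy)benzaldehyde | COCOc1cc(C=O)ccc1OC | intermediate
3 | 4-methoxy-3-(methoxymethoxy)phenyl formate | COCOc1cc(OC=O)ccc1OC | intermediate (not isolated)
4 | 4-methoxy-3-(methoxymethoxy)phenol | COCOc1cc(O)ccc1OC | intermediate
5 | 1-methoxy-2,4-bis(methoxymethoxy)benzene | COCOc1ccc(OC)c(OCOC)c1 | intermediate
6 | 1-bromo-3-methylbut-2-ene (prenyl bromide) | CC(C)=CCBr | starting material
7 | [3-methoxy-2,6-bis(methoxymethoxy)phenyl]lithium | [Li]c1c(OCOC)ccc(OC)c1OCOC | intermediate (not isolated)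
8 | 1-methoxy-2,4-bis(methoxymethoxy)-3-(3-methylbut-2-en-1-yl)benzene | COCOc1ccc(OC)c(OCOC)c1CC=C(C)C | intermediate
9 | 4-[3-methoxy-2,6-bis(methoxymethoxy)phenyl]-2-methylbutan-2-ol | COCOc1ccc(OC)c(OCOC)c1CCC(C)(C)O | intermediate
10 | 4-[3-bromo-5-methoxy-2,6-bis(methoxymethoxy)phenyl]-2-methylbutan-2-ol | COCOc1c(Br)cc(OC)c(OCOC)c1CCC(C)(C)O | intermediate
11 | {[4-(3-bromo-5-methoxy-2,6-bis(methoxymethoxy)phenyl)-2-methylbutan-2-yl]oxy}triethylsilane | COCOc1c(Br)cc(OC)c(OCOC)c1CCC(C)(C)O[Si](CC)(CC)CC | intermediate
12 | methyl 2-{5-methoxy-2,4-bis(methoxymethoxy)-3-[3-methyl-3-(triethylsilyloxy)butyl]phenyl}acetate | COC(=O)Cc1cc(OC)c(OCOC)c(CCC(C)(C)O[Si](CC)(CC)CC)c1OCOC | intermediate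
13 | methyl (Z)-3-hydroxy-2-{5-methoxy-2,4-bis(methoxymethoxy)-3-[3-methyl-3-(triethylsilyloxy)butyl]phenyl}prop-2-enoate | COC(=O)/C(=C\O)c1cc(OC)c(OCOC)c(CCC(C)(C)O[Si](CC)(CC)CC)c1OCOC | intermediate
14 | 3,5-bis(benzyloxy)phenol | Oc1cc(OCc2ccccc2)cc(OCc2ccccc2)c1 | starting material
15 | 3,5-bis(benzyloxy)-2-bromophenol | Oc1cc(OCc2ccccc2)cc(OCc2ccccc2)c1Br | intermediate
16 | [3,5-bis(benzyloxy)-2-bromophenoxy]trimethylsilane | C[Si](C)(C)Oc1cc(OCc2ccccc2)cc(OCc2ccccc2)c1Br | intermediate (not isolated)
17 | lithium 3,5-bis(benzyloxy)-2-(trimethylsilyl)phenoxide | [Li+].[O-]c1cc(OCc2ccccc2)cc(OCc2ccccc2)c1[Si](C)(C)C | intermediate (not isolated)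
18 | 3,5-bis(benzyloxy)-2-(trimethylsilyl)phenyl trifluoromethanesulfonate | C[Si](C)(C)c1c(OS(=O)(=O)C(F)(F)F)cc(OCc2ccccc2)cc1OCc1ccccc1 | intermediate
19 | 3,5-bis(benzyloxy)benzyne (3,5-bis(benzyloxy)-1,2-didehydrobenzene) | C1#CC(OCc2ccccc2)=CC(OCc2ccccc2)=C1 | intermediate (not isolated)
20 | 5,7-bis(benzyloxy)-3-{5-methoxy-2,4-bis(methoxymethoxy)-3-[3-methyl-3-(triethylsilyloxy)butyl]phenyl}-4H-chromen-4-one | COc1cc(-c2coc3cc(OCc4ccccc4)cc(OCc4ccccc4)c3c2=O)c(OCOC)c(CCC(C)(C)O[Si](CC)(CC)CC)c1OCOC | intermediate
21 | 5,7-dihydroxy-3-{5-methoxy-2,4-bis(methoxymethoxy)-3-[3-methyl-3-(triethylsilyloxy)butyl]phenyl}-4H-chromen-4-one | COc1cc(-c2coc3cc(O)cc(O)c3c2=O)c(OCOC)c(CCC(C)(C)O[Si](CC)(CC)CC)c1OCOC | intermediate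
22 | 5,7-dihydroxy-3-[2,4-dihydroxy-3-(3-hydroxy-3-methylbutyl)-5-methoxyphenyl]-4H-chromen-4-one | COc1cc(-c2coc3cc(O)cc(O)c3c2=O)c(O)c(CCC(C)(C)O)c1O | target

## Step count and least certain steps

Total: 14 steps (nine to enol ester 13 from 1, two to aryne precursor 18 from 14, the annulation, two deprotections). Longest linear sequence: 12 steps (steps 1–9, 12, 13, 14).

**Step 12 (key step, proposed new method).** The most likely failures are:
- C-arylation of the ambident enolate, after which the aryl anion would attack the formyl group and the adduct would fragment (formal insertion into the C–CHO bond);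
- protonation of the aryl anion before acyl capture, leaving an open aryl enol ether;
- consumption of the aryne by released methoxide;
- loss of the silyl ether to fluoride. This last would not change the final product, since both forms converge after step 14.

The fallback uses known chemistry, the Suzuki–Miyaura route to isoflavones. It sets out from 11 and comes back at 20. Bromide 11 is converted by bromine–lithium exchange (n-BuLi, THF, −78 °C) and trapping with 2-isopropoxy-4,4,5,5-tetramethyl-1,3,2-dioxaborolane into the pinacol boronate 2-{5-methoxy-2,4-bis(methoxymethoxy)-3-[3-methyl-3-(triethylsilyloxy)butyl]phenyl}-4,4,5,5-tetramethyl-1,3,2-dioxaborolane F1. Purchased 1-[2,4-bis(benzyloxy)-6-hydroxyphenyl]ethan-1-one F2 is condensed with N,N-dimethylformamide dimethyl acetal to the enaminone (E)-1-[2,4-bis(benzyloxy)-6-hydroxyphenyl]-3-(dimethylamino)prop-2-en-1-one F3, which iodine cyclizes to 5,7-bis(benzyloxy)-3-iodo-4H-chromen-4-one F4. Coupling of F1 with F4 (Pd(dppf)Cl2, K3PO4, dioxane–water, 80 °C) should give 20. This gives up the aryne disconnection (C3–C1' is formed instead) and makes steps 8–11 unnecessary.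

**Step 4.** The allylation may occur at the tertiary terminus of 6 (SN2′), giving the reverse-prenyl isomer, or metalation may be incomplete, so that separation from 5 becomes difficult. The fallback sets out from 5 and comes back at 9, replacing steps 4 and 5. Aryllithium 7 is quenched with iodine to give 2-iodo-4-methoxy-1,3-bis(methoxymethoxy)benzene F5. Sonogashira coupling with 2-methylbut-3-yn-2-ol (Pd(PPh3)2Cl2, CuI, Et3N) gives 4-[3-methoxy-2,6-bis(methoxymethoxy)phenyl]-2-methylbut-3-yn-2-ol F6. Hydrogenation of the triple bond (H2, Pd/C, EtOAc) should then give 9 with the tertiary alcohol already in place.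

**Step 8.** Oxidative addition into the electron-rich, ortho-substituted bromide may be slow, so that protodebromination of 11 or self-condensation of the methyl ester zinc enolate takes over. The fallback sets out from 11 and comes back at 12. Bromine–lithium exchange (n-BuLi, THF, −78 °C) and opening of ethylene oxide give 2-{5-methoxy-2,4-bis(methoxymethoxy)-3-[3-methyl-3-(triethylsilyloxy)butyl]phenyl}ethan-1-ol F7. Buffered oxidation (TEMPO, NaClO2, catalytic NaOCl, pH 6.7 phosphate, MeCN) gives 2-{5-methoxy-2,4-bis(methoxymethoxy)-3-[3-methyl-3-(triethylsilyloxy)butyl]phenyl}acetic acid F8. O-Methylation (MeI, K2CO3, DMF) then returns to 12.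

**Step 14.** Ionization of the tertiary alcohol under acid, followed by capture by the 2'- or 4'-phenol (chroman formation) or elimination, may compete with cleavage of the two aryl acetals. The fallback sets out from 21 and comes back at 22 without Brønsted acid. TMSOTf with 2,2'-bipyridyl (CH2Cl2, 0 °C → rt) converts the aryl methoxymethyl ethers into aryl silyl ethers, which water hydrolyses to 5,7-dihydroxy-3-{2,4-dihydroxy-5-methoxy-3-[3-methyl-3-(triethylsilyloxy)butyl]phenyl}-4H-chromen-4-one F9. Pyridine-buffered HF·pyridine (THF, 0 °C) then removes the triethylsilyl group to give 22.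

## Further compounds

F1 | step 12 | 2-{5-methoxy-2,4-bis(methoxymethoxy)-3-[3-methyl-3-(triethylsilyloxy)butyl]phenyl}-4,4,5,5-tetramethyl-1,3,2-dioxaborolane | COc1cc(B2OC(C)(C)C(C)(C)O2)c(OCOC)c(CCC(C)(C)O[Si](CC)(CC)CC)c1OCOC
F2 | step 12 | 1-[2,4-bis(benzyloxy)-6-hydroxyphenyl]ethan-1-one | CC(=O)c1c(O)cc(OCc2ccccc2)cc1OCc1ccccc1
F3 | step 12 | (E)-1-[2,4-bis(benzyloxy)-6-hydroxyphenyl]-3-(dimethylamino)prop-2-en-1-one | CN(C)/C=C/C(=O)c1c(O)cc(OCc2ccccc2)cc1OCc1ccccc1
F4 | step 12 | 5,7-bis(benzyloxy)-3-iodo-4H-chromen-4-one | O=c1c(I)coc2cc(OCc3ccccc3)cc(OCc3ccccc3)c12
F5 | step 4 | 2-iodo-4-methoxy-1,3-bis(methoxymethoxy)benzene | COCOc1ccc(OC)c(OCOC)c1I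
F6 | step 4 | 4-[3-methoxy-2,6-bis(methoxymethoxy)phenyl]-2-methylbut-3-yn-2-ol | COCOc1ccc(OC)c(OCOC)c1C#CC(C)(C)O
F7 | step 8 | 2-{5-methoxy-2,4-bis(methoxymethoxy)-3-[3-methyl-3-(triethylsilyloxy)butyl]phenyl}ethan-1-ol | OCCc1cc(OC)c(OCOC)c(CCC(C)(C)O[Si](CC)(CC)CC)c1OCOC
F8 | step 8 | 2-{5-methoxy-2,4-bis(methoxymethoxy)-3-[3-methyl-3-(triethylsilyloxy)butyl]phenyl}acetic acid | OC(=O)Cc1cc(OC)c(OCOC)c(CCC(C)(C)O[Si](CC)(CC)CC)c1OCOC
F9 | step 14 | 5,7-dihydroxy-3-{2,4-dihydroxy-5-methoxy-3-[3-methyl-3-(triethylsilyloxy)butyl]phenyl}-4H-chromen-4-one | COc1cc(-c2coc3cc(O)cc(O)c3c2=O)c(O)c(CCC(C)(C)O[Si](CC)(CC)CC)c1O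
A1 | alternative 1 | 6-methyl-6-(triethylsilyloxy)heptan-2-one | CC(=O)CCCC(C)(C)O[Si](CC)(CC)CC
A2 | alternative 1 | methyl 2-methoxyprop-2-enoate | COC(=O)C(=C)OC
A3 | alternative 1 | racemic 3-hydroxy-4-methoxy-2-[3-methyl-3-(triethylsilyloxy)butyl]cyclohex-2-en-1-one | COC1CCC(=O)C(CCC(C)(C)O[Si](CC)(CC)CC)=C1O
A4 | alternative 2 | 2,4-bis(benzyloxy)-6-[(tert-butyldimethylsilyl)oxy]benzoyl chloride | O=C(Cl)c1c(O[Si](C)(C)C(C)(C)C)cc(OCc2ccccc2)cc1OCc1ccccc1
A5 | alternative 2 | 4-[(E)-2-{5-methoxy-2,4-bis(methoxymethoxy)-3-[3-methyl-3-(triethylsilyloxy)butyl]phenyl}ethenyl]morpholine | COc1cc(/C=C/N2CCOCC2)c(OCOC)c(CCC(C)(C)O[Si](CC)(CC)CC)c1OCOC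
A6 | alternative 2 | 5,7-bis(benzyloxy)-3-{5-methoxy-2,4-bis(methoxymethoxy)-3-[3-methyl-3-(triethylsilyloxy)butyl]phenyl}-4H-chromen-4-one | COc1cc(-c2coc3cc(OCc4ccccc4)cc(OCc4ccccc4)c3c2=O)c(OCOC)c(CCC(C)(C)O[Si](CC)(CC)CC)c1OCOC
A7 | alternative 3 | 5,7-bis(benzyloxy)-3-ethynyl-4H-chromen-4-one | C#Cc1coc2cc(OCc3ccccc3)cc(OCc3ccccc3)c2c1=O
A8 | alternative 3 | pentacarbonyl{methoxy[1-(methoxymethoxy)-5-methyl-5-(triethylsilyloxy)hex-1-en-1-yl]methylidene}chromium (alkene geometry not specified) | COC(=[Cr](=C=O)(=C=O)(=C=O)(=C=O)=C=O)C(OCOC)=CCCC(C)(C)O[Si](CC)(CC)CC
A9 | alternative 3 | 5,7-bis(benzyloxy)-3-{2-hydroxy-5-methoxy-4-(methoxymethoxy)-3-[3-methyl-3-(triethylsilyloxy)butyl]phenyl}-4H-chromen-4-one | COc1cc(-c2coc3cc(OCc4ccccc4)cc(OCc4ccccc4)c3c2=O)c(O)c(CCC(C)(C)O[Si](CC)(CC)CC)c1OCOC
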